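## Analysis of the target

The target (24) is a flavan. Benzo ring A is fused to the dihydropyran ring C, C2 carries the catechol ring B, C3 carries a hydroxyl, and ring A carries oxygens at C5 and C7, the C7 oxygen being esterified by gallic acid. The two adjacent stereocentres are C2 (R) and C3 (S), with the aryl group and the hydroxyl trans on ring C, as in (+)-catechin. The molecule has six free phenols, among them a catechol and a pyrogallol that oxidise readily in base and air. The aryl ester is cleaved or transferred by base. The benzylic ether carbon C2 epimerises by ring opening in hot base and ionises in acid. The skeleton is not the difficulty. The difficulty is to place one acyl group on O7 while O5, a second phenol on the same 1,3,5-trioxygenated ring, the 3-hydroxyl and the phenols of ring B stay free. The end game must therefore be a neutral deprotection, and O7 must be the only orthogonal oxygen before it. The strategy rests on the following feature. O1 is an aryl alkyl ether oxygen on C8a, C8a and C5 are the two carbons ortho to C4a, and C7 is para to C4a. If ring A enters as a 2,6-dibromo-4-silyloxybenzyl unit, C8a and C5 are equivalent until ring C closes through C8a–O1. The bromine that is left marks C5, and O7 has been different from O5 from the first step.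

## Retrosynthetic reasoning

The target 24 is traced back to its hepta-O-benzyl derivative 23. All seven O–benzyl bonds are cut in one hydrogenolysis, which is neutral, spares the aryl ester and the C2–O1 bond, and releases the oxidation-prone phenols only at the end.

In 23 the ester C–O bond at O7 is cut, which gives phenol 20 and acid 21 (used as its chloride 22). O7 is the only free hydroxyl in 20, so the acylation needs no selectivity.

Phenol 20 comes from silyl ether 19 by cleavage of the O7–Si bond. In 19 the aryl C5–O bond is cut back to bromide 18. The bromine is the placeholder for O5, and the forward reaction is an intermolecular palladium-catalysed etherification that introduces O5 directly as a benzyl ether, so that it leaves in the last step with the others.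

Bromide 18 is opened at C8a–O1, which leads to the anti alcohol 17. This bond is chosen because the two C–Br bonds of 17 are equivalent, so the closure cannot give a regioisomer. It is also chosen because the C2–O bond stays intact, so the configuration at C2 is carried over. Cutting O1–C2 instead would ask for a clean inversion at an easily ionised benzylic carbon. The forward reaction closes ring C and, in the same event, fixes which carbon carries O1 and which carries the future O5.

Alcohol 17 is traced to ketone 16 by removal of the carbinol hydrogen at C2. The benzyloxy group on C3 can chelate a metal together with the carbonyl oxygen, so a chelating hydride reagent should set C2 anti to C3.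

Ketone 16 is cut at the bond between C2 and ring B, giving Weinreb amide 13 and the aryl Grignard reagent 15 made from bromide 14. Ring B enters late as a simple aryl metal, and the amide stops the addition at the ketone.

Amide 13 comes from imide 12 by exchange of the auxiliary. In 12 the C3–C4 bond is cut, which leads to the glycolate enolate 11 of imide 10 and the benzylic bromide 6. The auxiliary-controlled alkylation sets C3, and the benzyl ether that blocks the C3 oxygen in the key step is already part of the glycolate.

Imide 10 is assembled from oxazolidinone 7 and acid chloride 8. Bromide 6 is traced through alcohol 5 and aldehyde 4 to silyl ether 2 and phenol 1. The carbon that becomes C4 is introduced by formylation of aryllithium 3 at the position between the two bromines. This keeps the ring symmetric and places the silyloxy group para to the new carbon.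

## Alternatives that were turned down

Alternative 1: O1–C2 and C3–C4 are cut together. Ring C would arise from a hetero-Diels–Alder reaction between the ring-A o-quinone methide A3 and the (E)-enol carbonate A4 of ring B. A3 would be released by acid-catalysed dehydration of the o-hydroxybenzyl alcohol A2, which already carries the tribenzylgalloyl ester on the future O7. A chiral confined Brønsted acid would have to generate A3 and control the facial sense, giving A1.
- For it: two bonds, ring C and both stereocentres are formed in one step. The E geometry of A4 becomes the 2,3-trans relationship if the addition is concerted. A1 carries only hydrogenolysable groups, so 24 is one step away. On convergence and step count this plan is clearly stronger than the chosen one.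
- Against it: the regiochemistry depends on two opposed polarisations of A4. The enol oxygen directs the methylene carbon of A3 to the aryl-bearing carbon, which gives a 2-oxy-3-aryl chroman. The electron-rich styrene directs it to the oxygen-bearing carbon, as needed. The carbonate weakens the first effect but does not remove it.
- Against it: A3 is an ester-substituted, weakly basic quinone methide, and there is no close model for enantiocontrol with an acyclic enol carbonate. A stepwise pathway would also erode the trans selectivity.
- Against it: A2 needs three differently substituted oxygens on one ring, so the O5/O7 problem is moved into the preparation of A2 and not solved.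
- Comparison: the chosen route is longer. In return each stereocentre is set by a reaction of predictable sense, and the regiochemistry of ring A follows from symmetry.

Alternative 2: the C2–C3 bond is cut. The mixed O-aryl O-methyl acetal A6, whose ring A carries an ortho (Z)-vinylsilane, would be ionised by a chiral confined Brønsted acid to an aryloxycarbenium ion. The silicon-bearing carbon attacks C2 in a 6-endo closure, and loss of silicon from the β-silyl benzylic cation gives flav-3-ene A5.
- For it: the method is catalytic in the chiral controller, and on this point it is stronger than the auxiliary-based route. The β-silyl effect matches the benzylic C4. The C3=C4 alkene of A5 allows the 3-hydroxyl to be installed anti to the C2 aryl group by hydroboration–oxidation.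
- Against it: only C2 is set in the key step. Its control depends on a chiral counteranion distinguishing the faces of a strongly stabilised, nearly planar cation flanked by two aryl groups. C3 then needs a further step with its own regiochemical and facial demands.
- Against it: A6 requires ring A with four different substituents, so the three oxygens must again be differentiated step by step, and a Z-vinylsilane must be built.
- Against it: after A5 there remain hydroboration–oxidation, handling of the free 3-hydroxyl, desilylation, acylation and hydrogenolysis.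
- Comparison: the chosen route sets both stereocentres before ring closure and needs no oxygen differentiation, at the cost of a stoichiometric auxiliary.

Alternative 3: the C4–C4a bond is cut. In the erythro epoxy aryl ether A8, ring A would attack the epoxide CH2 under a Lewis acid or in a strongly hydrogen-bond-donating fluorinated alcohol. This 6-endo Friedel–Crafts closure gives A7.
- For it: ring A is very nucleophilic and no transition metal is needed. Both stereocentres are present in A8 and are carried through, because neither the C3–O bond nor C2 is touched; this is the same logic as in the chosen route and equally strong. The 3-hydroxyl appears free.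
- Against it: the two ortho positions of ring A in A8 are not equivalent. One is next to the carbonate and one next to the silyloxy group, so the assignment of O5 and O7 rests on an electronic bias and not on symmetry.
- Against it: the benzylic C2–O bond, para to an alkoxy group of ring B, is the most acid-labile bond in A8. It may ionise before the epoxide opens, with epimerisation or fragmentation.
- Against it: 5-exo attack at the inner epoxide carbon competes.
- Against it: A8 needs an unsymmetrically protected phenol to be etherified at a benzylic carbinol with inversion, and the free 3-hydroxyl of A7 competes in the later acylation of O7.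
- Comparison: the step count is similar. The chosen route forms the ring under basic conditions, away from the acid-sensitive C2, and has no regiochemical question.

Key step: step 10

Remark: the SMILES is read as (2R,3S), the (+)-catechin series, and compounds 1, 7, 8, 14 and 21 are taken as purchasable.

## Route

Step 1
Reactants: 1 3,5-dibromophenol
Product: 2 (3,5-dibromophenoxy)triisopropylsilane
Conditions: TIPSCl, imidazole, DMF, rt
Reagents that add atoms: triisopropylsilyl chloride, CC(C)[Si](Cl)(C(C)C)C(C)C
Why: Standard silylation of a phenol. The bulky silyl ether is a poor director of lithiation, shields its own ortho positions and tolerates the carbonate bases used later.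

Step 2
Reactants: 2 (3,5-dibromophenoxy)triisopropylsilane
Product: 4 2,6-dibromo-4-(triisopropylsilyloxy)benzaldehyde, via aryllithium 3 (not isolated)
Conditions: LiN(iPr)2, THF, −78 °C; DMF, −78 → 0 °C; aq. NH4Cl
Reagents that add atoms: N,N-dimethylformamide, CN(C)C=O
Why: The C–H flanked by two bromines is the most acidic, so deprotonation occurs there (directed ortho-metalation). At −78 °C aryllithium 3 does not lose LiBr and is formylated by DMF.

Step 3
Reactants: 4 2,6-dibromo-4-(triisopropylsilyloxy)benzaldehyde
Product: 5 [2,6-dibromo-4-(triisopropylsilyloxy)phenyl]methanol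
Conditions: NaBH4, THF/EtOH, 0 °C
Reagents that add atoms: none
Why: Borohydride reduction of an aryl aldehyde; aryl bromides and the aryl silyl ether are inert under these conditions.

Step 4
Reactants: 5 [2,6-dibromo-4-(triisopropylsilyloxy)phenyl]methanol
Product: 6 [3,5-dibromo-4-(bromomethyl)phenoxy]triisopropylsilane
Conditions: CBr4, PPh3, CH2Cl2, 0 °C
Reagents that add atoms: carbon tetrabromide, BrC(Br)(Br)Br
Why: Appel bromination of a primary benzylic alcohol under neutral conditions, which keeps the silyl ether intact.

Step 5
Reactants: 7 (R)-4-benzyloxazolidin-2-one; 8 benzyloxyacetyl chloride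
Product: 10 (R)-4-benzyl-3-(2-benzyloxyacetyl)oxazolidin-2-one, via N-lithio oxazolidinone 9 (not isolated)
Conditions: n-BuLi, THF, −78 °C; then 8, −78 → 0 °C
Reagents that add atoms: none
Why: N-Acylation of the lithiated auxiliary with an acid chloride, the standard entry to an Evans glycolate imide.

Step 6
Reactants: 10 (R)-4-benzyl-3-(2-benzyloxyacetyl)oxazolidin-2-one; 6 [3,5-dibromo-4-(bromomethyl)phenoxy]triisopropylsilane
Product: 12 (R)-4-benzyl-3-{(S)-2-benzyloxy-3-[2,6-dibromo-4-(triisopropylsilyloxy)phenyl]propanoyl}oxazolidin-2-one, via sodium Z-enolate 11 (not isolated)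
Conditions: NaN(SiMe3)2, THF, −78 °C; then 6, −78 → −45 °C
Reagents that add atoms: none
Why: Evans glycolate alkylation. In the chelated Z-enolate 11 the benzyl group of the (R)-auxiliary covers one face, so the benzylic bromide enters from the other and the new stereocentre (the later C3) should be S.

Step 7
Reactants: 12 (R)-4-benzyl-3-{(S)-2-benzyloxy-3-[2,6-dibromo-4-(triisopropylsilyloxy)phenyl]propanoyl}oxazolidin-2-one
Product: 13 (S)-2-benzyloxy-3-[2,6-dibromo-4-(triisopropylsilyloxy)phenyl]-N-methoxy-N-methylpropanamide
Conditions: MeONHMe·HCl, AlMe3, CH2Cl2, 0 °C → rt; aq. HCl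
Reagents that add atoms: N,O-dimethylhydroxylamine hydrochloride, CNOC.Cl
Why: Weinreb transamination of an N-acyl oxazolidinone with the aluminium amide. The exocyclic carbonyl is attacked, the auxiliary 7 is released for recovery and the α-stereocentre is not enolised.

Step 8
Reactants: 14 4-bromo-1,2-bis(benzyloxy)benzene; 13 (S)-2-benzyloxy-3-[2,6-dibromo-4-(triisopropylsilyloxy)phenyl]-N-methoxy-N-methylpropanamide
Product: 16 (S)-2-benzyloxy-1-[3,4-bis(benzyloxy)phenyl]-3-[2,6-dibromo-4-(triisopropylsilyloxy)phenyl]propan-1-one, via aryl Grignard reagent 15 (not isolated)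
Conditions: 14, Mg, cat. I2, THF, 50 °C; then 13, THF, 0 °C; aq. NH4Cl
Reagents that add atoms: none
Why: Weinreb ketone synthesis. The chelated tetrahedral adduct holds until work-up, so no over-addition or α-epimerisation is expected. A Grignard reagent is used because it does not exchange with the aryl bromides of 13, as an aryllithium might.

Step 9
Reactants: 16 (S)-2-benzyloxy-1-[3,4-bis(benzyloxy)phenyl]-3-[2,6-dibromo-4-(triisopropylsilyloxy)phenyl]propan-1-one
Product: 17 (1R,2S)-2-benzyloxy-1-[3,4-bis(benzyloxy)phenyl]-3-[2,6-dibromo-4-(triisopropylsilyloxy)phenyl]propan-1-ol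
Conditions: Zn(BH4)2, Et2O/CH2Cl2, −30 → 0 °C
Reagents that add atoms: none
Why: Chelation-controlled reduction (Cram chelate model). Zinc binds the carbonyl and the α-benzyloxy oxygen in a five-membered chelate and hydride attacks from the side of the α-hydrogen, which should give the anti (1R,2S) alcohol.

Step 10
Reactants: 17 (1R,2S)-2-benzyloxy-1-[3,4-bis(benzyloxy)phenyl]-3-[2,6-dibromo-4-(triisopropylsilyloxy)phenyl]propan-1-ol
Product: 18 (2R,3S)-3-benzyloxy-2-[3,4-bis(benzyloxy)phenyl]-5-bromo-7-(triisopropylsilyloxy)chromane
Conditions: Pd(OAc)2 (5 mol %), rac-2-(di-tert-butylphosphino)-1,1′-binaphthyl (6 mol %), Cs2CO3, toluene, 70 °C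
Reagents that add atoms: none
Why: Pd(OAc)2 is reduced in the flask to zerovalent palladium, which inserts into one of the two C–Br bonds of 17; these are interchanged by rotation about the aryl–CH2 bond, so either insertion leads to the same product. Cs2CO3 deprotonates the palladium-bound C1 hydroxyl, and the aryl(alkoxo)palladium chelate undergoes C–O reductive elimination, forming C8a–O1. The closest known reaction type is the intramolecular Buchwald–Hartwig etherification of 3-(2-bromoaryl)propanols, which gives chromans from secondary alcohols. Ring C closes as a six-membered ring in the exo sense at the aryl carbon, by reductive elimination from a seven-membered palladacycle. No stereocentre is formed: the C–O bond of the carbinol stays intact, so (1R) in 17 becomes (2R) in 18 and the anti relationship becomes 2,3-trans. Reductive elimination must outrun β-hydride elimination of the benzylic alkoxide, which the bulky, electron-rich di-tert-butylbiaryl phosphine favours. Only the six-membered ether can form because the C3 oxygen is blocked as its benzyl ether, and the reaction stops after one coupling because no free hydroxyl remains. The surviving bromine sits at C5 and the silyloxy group at C7.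

Step 11
Reactants: 18 (2R,3S)-3-benzyloxy-2-[3,4-bis(benzyloxy)phenyl]-5-bromo-7-(triisopropylsilyloxy)chromane
Product: 19 (2R,3S)-3,5-bis(benzyloxy)-2-[3,4-bis(benzyloxy)phenyl]-7-(triisopropylsilyloxy)chromane
Conditions: BnOH, [Pd(C3H5)Cl]2, RockPhos (2-(di-tert-butylphosphino)-3-methoxy-6-methyl-2′,4′,6′-triisopropylbiphenyl), Cs2CO3, toluene, 90 °C
Reagents that add atoms: benzyl alcohol, OCc1ccccc1
Why: Intermolecular Buchwald–Hartwig etherification of an aryl bromide with a primary alcohol. The hindered biaryl phosphine favours C–O reductive elimination over β-hydride elimination from the palladium benzyloxide.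

Step 12
Reactants: 19 (2R,3S)-3,5-bis(benzyloxy)-2-[3,4-bis(benzyloxy)phenyl]-7-(triisopropylsilyloxy)chromane
Product: 20 (2R,3S)-3,5-bis(benzyloxy)-2-[3,4-bis(benzyloxy)phenyl]chroman-7-ol
Conditions: Bu4NF, THF, 0 °C; aq. NH4Cl
Reagents that add atoms: none
Why: Fluoride cleavage of the aryl silyl ether. Benzyl ethers are untouched, so O7 becomes the only free hydroxyl.

Step 13
Reactants: 20 (2R,3S)-3,5-bis(benzyloxy)-2-[3,4-bis(benzyloxy)phenyl]chroman-7-ol; 21 3,4,5-tris(benzyloxy)benzoic acid
Product: 23 (2R,3S)-3,5-bis(benzyloxy)-2-[3,4-bis(benzyloxy)phenyl]chroman-7-yl 3,4,5-tris(benzyloxy)benzoate, via tribenzylgalloyl chloride 22 (not isolated)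
Conditions: 21, (COCl)2, cat. DMF, CH2Cl2, rt, concentrate; then 20, Et3N, DMAP, CH2Cl2, 0 °C → rt
Reagents that add atoms: none
Why: Acylation of a phenol with an acid chloride under nucleophilic catalysis. No selectivity is needed because 20 has a single hydroxyl.

Step 14
Reactants: 23 (2R,3S)-3,5-bis(benzyloxy)-2-[3,4-bis(benzyloxy)phenyl]chroman-7-yl 3,4,5-tris(benzyloxy)benzoate
Product: 24 target
Conditions: H2 (1 atm), Pd(OH)2/C, THF/MeOH, rt
Reagents that add atoms: none
Why: Hydrogenolysis of seven benzyl ethers under neutral conditions. The aryl ester and the C2–O1 bond of the chroman should survive, and the absence of base avoids ester transfer and C2 epimerisation. The product is handled with exclusion of air.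

## Compound list

1 | 3,5-dibromophenol | Oc1cc(Br)cc(Br)c1 | starting material
2 | (3,5-dibromophenoxy)triisopropylsilane | CC(C)[Si](Oc1cc(Br)cc(Br)c1)(C(C)C)C(C)C | intermediate
3 | [2,6-dibromo-4-(triisopropylsilyloxy)phenyl]lithium | [Li]c1c(Br)cc(O[Si](C(C)C)(C(C)C)C(C)C)cc1Br | intermediate (not isolated)
4 | 2,6-dibromo-4-(triisopropylsilyloxy)benzaldehyde | O=Cc1c(Br)cc(O[Si](C(C)C)(C(C)C)C(C)C)cc1Br | intermediate
5 | [2,6-dibromo-4-(triisopropylsilyloxy)phenyl]methanol | OCc1c(Br)cc(O[Si](C(C)C)(C(C)C)C(C)C)cc1Br | intermediate
6 | [3,5-dibromo-4-(bromomethyl)phenoxy]triisopropylsilane | BrCc1c(Br)cc(O[Si](C(C)C)(C(C)C)C(C)C)cc1Br | intermediate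
7 | (R)-4-benzyloxazolidin-2-one | O=C1N[C@H](Cc2ccccc2)CO1 | starting material
8 | benzyloxyacetyl chloride | O=C(Cl)COCc1ccccc1 | starting material
9 | lithium (R)-4-benzyl-2-oxooxazolidin-3-ide | [Li]N1[C@H](Cc2ccccc2)COC1=O | intermediate (not isolated)
10 | (R)-4-benzyl-3-(2-benzyloxyacetyl)oxazolidin-2-one | O=C(COCc1ccccc1)N1[C@H](Cc2ccccc2)COC1=O | intermediate
11 | sodium (Z)-enolate of 10 | [Na]O/C(=C\OCc1ccccc1)N1[C@H](Cc2ccccc2)COC1=O | intermediate (not isolated)
12 | (R)-4-benzyl-3-{(S)-2-benzyloxy-3-[2,6-dibromo-4-(triisopropylsilyloxy)phenyl]propanoyl}oxazolidin-2-one | O=C([C@H](Cc1c(Br)cc(O[Si](C(C)C)(C(C)C)C(C)C)cc1Br)OCc1ccccc1)N1[C@H](Cc2ccccc2)COC1=O | intermediate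
13 | (S)-2-benzyloxy-3-[2,6-dibromo-4-(triisopropylsilyloxy)phenyl]-N-methoxy-N-methylpropanamide | CON(C)C(=O)[C@H](Cc1c(Br)cc(O[Si](C(C)C)(C(C)C)C(C)C)cc1Br)OCc1ccccc1 | intermediate
14 | 4-bromo-1,2-bis(benzyloxy)benzene | Brc1ccc(OCc2ccccc2)c(OCc2ccccc2)c1 | starting material
15 | [3,4-bis(benzyloxy)phenyl]magnesium bromide | Br[Mg]c1ccc(OCc2ccccc2)c(OCc2ccccc2)c1 | intermediate (not isolated)
16 | (S)-2-benzyloxy-1-[3,4-bis(benzyloxy)phenyl]-3-[2,6-dibromo-4-(triisopropylsilyloxy)phenyl]propan-1-one | O=C(c1ccc(OCc2ccccc2)c(OCc2ccccc2)c1)[C@H](Cc1c(Br)cc(O[Si](C(C)C)(C(C)C)C(C)C)cc1Br)OCc1ccccc1 | intermediate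
17 | (1R,2S)-2-benzyloxy-1-[3,4-bis(benzyloxy)phenyl]-3-[2,6-dibromo-4-(triisopropylsilyloxy)phenyl]propan-1-ol | CC(C)[Si](Oc1cc(Br)c(C[C@H](OCc2ccccc2)[C@H](O)c2ccc(OCc3ccccc3)c(OCc3ccccc3)c2)c(Br)c1)(C(C)C)C(C)C | intermediate
18 | (2R,3S)-3-benzyloxy-2-[3,4-bis(benzyloxy)phenyl]-5-bromo-7-(triisopropylsilyloxy)chromane | CC(C)[Si](Oc1cc(Br)c2c(c1)O[C@H](c1ccc(OCc3ccccc3)c(OCc3ccccc3)c1)[C@@H](OCc1ccccc1)C2)(C(C)C)C(C)C | intermediate
19 | (2R,3S)-3,5-bis(benzyloxy)-2-[3,4-bis(benzyloxy)phenyl]-7-(triisopropylsilyloxy)chromane | CC(C)[Si](Oc1cc(OCc3ccccc3)c2c(c1)O[C@H](c1ccc(OCc3ccccc3)c(OCc3ccccc3)c1)[C@@H](OCc1ccccc1)C2)(C(C)C)C(C)C | intermediate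
20 | (2R,3S)-3,5-bis(benzyloxy)-2-[3,4-bis(benzyloxy)phenyl]chroman-7-ol | Oc1cc(OCc3ccccc3)c2c(c1)O[C@H](c1ccc(OCc3ccccc3)c(OCc3ccccc3)c1)[C@@H](OCc1ccccc1)C2 | intermediate
21 | 3,4,5-tris(benzyloxy)benzoic acid | OC(=O)c1cc(OCc2ccccc2)c(OCc2ccccc2)c(OCc2ccccc2)c1 | starting material
22 | 3,4,5-tris(benzyloxy)benzoyl chloride | O=C(Cl)c1cc(OCc2ccccc2)c(OCc2ccccc2)c(OCc2ccccc2)c1 | intermediate (not isolated)
23 | (2R,3S)-3,5-bis(benzyloxy)-2-[3,4-bis(benzyloxy)phenyl]chroman-7-yl 3,4,5-tris(benzyloxy)benzoate | O=C(Oc1cc(OCc3ccccc3)c2c(c1)O[C@H](c1ccc(OCc3ccccc3)c(OCc3ccccc3)c1)[C@@H](OCc1ccccc1)C2)c1cc(OCc2ccccc2)c(OCc2ccccc2)c(OCc2ccccc2)c1 | intermediate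
24 | target | O=C(Oc1cc(O)c2c(c1)O[C@H](c1ccc(O)c(O)c1)[C@@H](O)C2)c1cc(O)c(O)c(O)c1 | target

## Step count and least certain steps

Total step count: 14. Longest linear sequence: 13 steps (1 → 2 → 4 → 5 → 6 → 12 → 13 → 16 → 17 → 18 → 19 → 20 → 23 → 24). Step 5 is the only step off this line.

**Step 10 (key step).**
- Risk: the most likely failure is β-hydride elimination from the palladium-bound benzylic alkoxide. This oxidises the carbinol to the aryl ketone and removes a bromine by reduction. Slow loss of the silyl group under hot carbonate is the second concern.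
- A change of metal to CuI with a phenanthroline ligand (Ullmann etherification) would be tried as a variation of conditions.
- Fallback: the polarity of the closure is reversed, while the two equivalent bromines still tell C8a from C5. It sets out from ketone 16 and returns at 18.
- Ketone 16 is reduced under non-chelating Felkin–Anh control (KBH(s-Bu)3, THF, −78 °C) to the syn alcohol (1S,2S)-2-benzyloxy-1-[3,4-bis(benzyloxy)phenyl]-3-[2,6-dibromo-4-(triisopropylsilyloxy)phenyl]propan-1-ol F1.
- Bromine–lithium exchange at one of the equivalent bromines (n-BuLi, 2.1 equiv, THF, −78 °C), borylation with B(OMe)3 and oxidation (NaBO3·4H2O) should give (1S,2S)-2-benzyloxy-1-[3,4-bis(benzyloxy)phenyl]-3-[2-bromo-6-hydroxy-4-(triisopropylsilyloxy)phenyl]propan-1-ol F2.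
- A Mitsunobu reaction (PPh3, diisopropyl azodicarboxylate, THF) then closes O1–C2 with inversion at the benzylic carbon and gives 18.

**Step 11.**
- Risk: β-hydride elimination from the palladium benzyloxide would replace the C5 bromine by hydrogen, and the alkoxide may attack silicon and strip the C7 silyl group.
- Fallback: from 18, returning at 19.
- Miyaura borylation (B2pin2, Pd(dppf)Cl2, KOAc, dioxane, 80 °C) gives 2-[(2R,3S)-3-benzyloxy-2-[3,4-bis(benzyloxy)phenyl]-7-(triisopropylsilyloxy)chroman-5-yl]-4,4,5,5-tetramethyl-1,3,2-dioxaborolane F3.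
- Oxidation (NaBO3·4H2O, THF/H2O) gives (2R,3S)-3-benzyloxy-2-[3,4-bis(benzyloxy)phenyl]-7-(triisopropylsilyloxy)chroman-5-ol F4.
- Benzylation (BnBr, K2CO3, DMF) gives 19.

**Step 9.**
- Risk: incomplete chelation, with the other ether oxygens competing for zinc, would lower the facial selectivity and give the syn epimer as well.
- Fallback: control is moved from the substrate to the catalyst. Ketone 16 is reduced to 17 by Noyori-type asymmetric transfer hydrogenation with RuCl(p-cymene)[(S,S)-TsDPEN] in HCO2H/Et3N. The ligand enantiomer is chosen to deliver the (1R) carbinol; by analogy with simple aryl ketones this is expected to be the (S,S) form. This fallback makes no new compound (F0).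

**Step 6.**
- Risk: substitution at the benzylic carbon, which has two ortho bromines, may be slow, while enolate 11 decomposes above about −40 °C. The result would be low conversion.
- Fallback: the C4a–C4 bond is formed in place of C3–C4, with C3 taken from the chiral pool. It sets out from 2 and returns at 13.
- Aryllithium 3, made as in step 2, is transmetalated with MgBr2·OEt2 at −78 °C to [2,6-dibromo-4-(triisopropylsilyloxy)phenyl]magnesium bromide F5.
- With catalytic CuI, F5 opens methyl (S)-oxirane-2-carboxylate F6 at its CH2 group (−40 → −20 °C) to give methyl (S)-3-[2,6-dibromo-4-(triisopropylsilyloxy)phenyl]-2-hydroxypropanoate F7.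
- O-Benzylation with benzyl 2,2,2-trichloroacetimidate and catalytic TfOH gives methyl (S)-2-benzyloxy-3-[2,6-dibromo-4-(triisopropylsilyloxy)phenyl]propanoate F8.
- AlMe3 and MeONHMe·HCl convert F8 into 13.
- This path is shorter than steps 3–7 but depends on a hindered, thermally fragile aryl metal, which is why it is the fallback and not the main route.

**Step 2.**
- Risk: loss of LiBr from 3 (aryne formation) if the temperature rises, or competing deprotonation next to the silyloxy group.
- Fallback: a purchased arene that already carries the benzylic carbon, 3,5-dibromo-4-methylphenol F9, is used.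
- Silylation (TIPSCl, imidazole, DMF) gives (3,5-dibromo-4-methylphenoxy)triisopropylsilane F10.
- Wohl–Ziegler bromination (N-bromosuccinimide, AIBN, PhCF3, 80 °C) gives 6. This bypasses steps 2 to 4.

## Further compounds

F1 | step 10 | (1S,2S)-2-benzyloxy-1-[3,4-bis(benzyloxy)phenyl]-3-[2,6-dibromo-4-(triisopropylsilyloxy)phenyl]propan-1-ol | CC(C)[Si](Oc1cc(Br)c(C[C@H](OCc2ccccc2)[C@@H](O)c2ccc(OCc3ccccc3)c(OCc3ccccc3)c2)c(Br)c1)(C(C)C)C(C)C
F2 | step 10 | (1S,2S)-2-benzyloxy-1-[3,4-bis(benzyloxy)phenyl]-3-[2-bromo-6-hydroxy-4-(triisopropylsilyloxy)phenyl]propan-1-ol | CC(C)[Si](Oc1cc(Br)c(C[C@H](OCc2ccccc2)[C@@H](O)c2ccc(OCc3ccccc3)c(OCc3ccccc3)c2)c(O)c1)(C(C)C)C(C)C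
F3 | step 11 | 2-[(2R,3S)-3-benzyloxy-2-[3,4-bis(benzyloxy)phenyl]-7-(triisopropylsilyloxy)chroman-5-yl]-4,4,5,5-tetramethyl-1,3,2-dioxaborolane | CC(C)[Si](Oc1cc(B3OC(C)(C)C(C)(C)O3)c2c(c1)O[C@H](c1ccc(OCc3ccccc3)c(OCc3ccccc3)c1)[C@@H](OCc1ccccc1)C2)(C(C)C)C(C)C
F4 | step 11 | (2R,3S)-3-benzyloxy-2-[3,4-bis(benzyloxy)phenyl]-7-(triisopropylsilyloxy)chroman-5-ol | CC(C)[Si](Oc1cc(O)c2c(c1)O[C@H](c1ccc(OCc3ccccc3)c(OCc3ccccc3)c1)[C@@H](OCc1ccccc1)C2)(C(C)C)C(C)C
F0 | step 9 | none | none
F5 | step 6 | [2,6-dibromo-4-(triisopropylsilyloxy)phenyl]magnesium bromide | Br[Mg]c1c(Br)cc(O[Si](C(C)C)(C(C)C)C(C)C)cc1Br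
F6 | step 6 | methyl (S)-oxirane-2-carboxylate | COC(=O)[C@@H]1CO1
F7 | step 6 | methyl (S)-3-[2,6-dibromo-4-(triisopropylsilyloxy)phenyl]-2-hydroxypropanoate | COC(=O)[C@@H](O)Cc1c(Br)cc(O[Si](C(C)C)(C(C)C)C(C)C)cc1Br
F8 | step 6 | methyl (S)-2-benzyloxy-3-[2,6-dibromo-4-(triisopropylsilyloxy)phenyl]propanoate | COC(=O)[C@@H](OCc1ccccc1)Cc1c(Br)cc(O[Si](C(C)C)(C(C)C)C(C)C)cc1Br
F9 | step 2 | 3,5-dibromo-4-methylphenol | Cc1c(Br)cc(O)cc1Br
F10 | step 2 | (3,5-dibromo-4-methylphenoxy)triisopropylsilane | Cc1c(Br)cc(O[Si](C(C)C)(C(C)C)C(C)C)cc1Br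
A1 | alternative 1 | hexa-O-benzyl 3-O-benzyloxycarbonyl derivative of the target | O=C(Oc1cc(OCc3ccccc3)c2c(c1)O[C@H](c3ccc(OCc4ccccc4)c(OCc4ccccc4)c3)[C@@H](OC(=O)OCc3ccccc3)C2)c1cc(OCc2ccccc2)c(OCc2ccccc2)c(OCc2ccccc2)c1
A2 | alternative 1 | 3-benzyloxy-5-hydroxy-4-(hydroxymethyl)phenyl 3,4,5-tris(benzyloxy)benzoate | OCc1c(O)cc(OC(=O)c2cc(OCc3ccccc3)c(OCc3ccccc3)c(OCc3ccccc3)c2)cc1OCc1ccccc1
A3 | alternative 1 | 5-benzyloxy-4-methylidene-3-oxocyclohexa-1,5-dien-1-yl 3,4,5-tris(benzyloxy)benzoate | C=C1C(=O)C=C(OC(=O)c2cc(OCc3ccccc3)c(OCc3ccccc3)c(OCc3ccccc3)c2)C=C1OCc1ccccc1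
A4 | alternative 1 | benzyl (E)-2-[3,4-bis(benzyloxy)phenyl]ethenyl carbonate | O=C(OCc1ccccc1)O/C=C/c1ccc(OCc2ccccc2)c(OCc2ccccc2)c1
A5 | alternative 2 | (S)-5-benzyloxy-2-[3,4-bis(benzyloxy)phenyl]-7-(triisopropylsilyloxy)-2H-chromene, spatially configured at C2 as the target | CC(C)[Si](Oc1cc(OCc3ccccc3)c2c(c1)O[C@H](c1ccc(OCc3ccccc3)c(OCc3ccccc3)c1)C=C2)(C(C)C)C(C)C
A6 | alternative 2 | (Z)-{2-[2-{[3,4-bis(benzyloxy)phenyl](methoxy)methoxy}-6-benzyloxy-4-(triisopropylsilyloxy)phenyl]ethenyl}trimethylsilane, mixture at the acetal carbon | COC(Oc1cc(O[Si](C(C)C)(C(C)C)C(C)C)cc(OCc2ccccc2)c1/C=C\[Si](C)(C)C)c1ccc(OCc2ccccc2)c(OCc2ccccc2)c1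
A7 | alternative 3 | 3′,4′-di-O-benzyl-5-O-benzyloxycarbonyl-7-O-triisopropylsilyl catechin | CC(C)[Si](Oc1cc(OC(=O)OCc3ccccc3)c2c(c1)O[C@H](c1ccc(OCc3ccccc3)c(OCc3ccccc3)c1)[C@@H](O)C2)(C(C)C)C(C)C
A8 | alternative 3 | benzyl 3-{(R)-[3,4-bis(benzyloxy)phenyl][(S)-oxiran-2-yl]methoxy}-5-(triisopropylsilyloxy)phenyl carbonate | CC(C)[Si](Oc1cc(OC(=O)OCc2ccccc2)cc(O[C@H](c2ccc(OCc3ccccc3)c(OCc3ccccc3)c2)[C@@H]2CO2)c1)(C(C)C)C(C)C
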